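Ring A of the 2,3-dihydrobenzofuran (C3a, C4, C5, C6, C7, C7a) is cut at C6–C7, C4–C5 and C3a–C4, after a disposable oxygen is added back at C4. This leaves a trans-2-aryl-3-methyl-2,3-dihydrofuran bearing a methoxycarbene–Cr(CO)5 group, (E)-pent-3-en-1-yne and one CO ligand.
The cut is possible because ring A shares only its C3a–C7a edge with the heterocycle and carries OMe on C7 (next to C7a), H on C6 and the propenyl group on C5. That is the pattern a carbene carbon, a terminal alkyne and CO lay down around an enol-ether C=C.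
The carbene complex is cut at the carbene carbon (vinyllithium, Cr(CO)6, MeOTf), the dihydrofuran at its O–C(sp2) bond (alkynol cycloisomerisation), and the alkynol at the carbinol–propargyl bond (aldehyde plus chiral allenylzinc).
Forward order: ring B aldehyde, anti homopropargylic alcohol, dihydrofuran ring, carbene complex, ring A by benzannulation, removal of the C4 oxygen via the triflate, desilylation.
Stereochemistry: C3 comes from (R)-but-3-yn-2-ol with net inversion, C2 from the anti-selective cyclic transition state of the allenylzinc addition, and the E-alkene from (E)-1-bromoprop-1-ene; no later step touches them.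

Key step: step 8

Abbreviation: Ar = 3,4-dimethoxy-5-(triisopropylsilyloxy)phenyl (ring B as its TIPS ether).
Assumption: in the arene complexes the Cr(CO)3 group sits on ring A, the ring formed on the metal; their SMILES show the arene and a Cr(CO)3 fragment joined by a dot, the η6 bond being understood.

Step 1
Reactants: 1 3-hydroxy-4,5-dimethoxybenzaldehyde
Product: 2 3,4-dimethoxy-5-(triisopropylsilyloxy)benzaldehyde
Conditions: TIPSCl, imidazole, DMF, rt
Reagents that add atoms: triisopropylsilyl chloride, CC(C)[Si](Cl)(C(C)C)C(C)C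
Why: Standard phenol silylation; the bulky TIPS ether has no benzylic hydrogens, should resist Et2Zn, t-BuLi at low temperature, the carbene chemistry and formate, and comes off at the end with fluoride without affecting the propenyl group.

Step 2
Reactants: 3 (R)-but-3-yn-2-ol
Product: 4 (R)-but-3-yn-2-yl methanesulfonate
Conditions: MsCl, Et3N, CH2Cl2, −78 → 0 °C
Reagents that add atoms: methanesulfonyl chloride, CS(=O)(=O)Cl
Why: O-sulfonylation of a secondary alcohol leaves the stereocentre untouched, so the R configuration is carried into the propargylic mesylate.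

Step 3
Reactants: 2 3,4-dimethoxy-5-(triisopropylsilyloxy)benzaldehyde; 4 (R)-but-3-yn-2-yl methanesulfonate
Product: 6 (1S,2S)-1-Ar-2-methylbut-3-yn-1-ol, via (P)-buta-1,2-dienyl(ethyl)zinc 5 (not isolated)
Conditions: Pd(OAc)2 (5 mol %), PPh3 (5 mol %), Et2Zn (3 equiv), THF, −78 → −20 °C; aq NH4Cl
Reagents that add atoms: none
Why: Marshall propargylation: zerovalent palladium displaces the mesylate anti (SN2'), transmetalation gives the configurationally defined allenylzinc, and its SE2' addition through a cyclic transition state with aryl and methyl apart should favour the anti alcohol; net inversion at the propargylic carbon makes the methyl-bearing carbon S, the anti preference makes the carbinol carbon S, and the minor syn isomer is removed by chromatography.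

Step 4
Reactants: 6 (1S,2S)-1-Ar-2-methylbut-3-yn-1-ol
Product: 7 (2S,3S)-2-Ar-3-methyl-2,3-dihydrofuran
Conditions: Mo(CO)6 (30 mol %), Et3N, Et2O, hν (350 nm), 1 h; then 6, rt
Reagents that add atoms: none
Why: Molybdenum-catalysed alkynol endo-cycloisomerisation: the Et3N·Mo(CO)5 catalyst turns the terminal alkyne into a metal vinylidene, the hydroxyl adds to its α-carbon and protodemetalation releases the endocyclic enol ether, neither stereocentre taking part.

Step 5
Reactants: 7 (2S,3S)-2-Ar-3-methyl-2,3-dihydrofuran; 8 chromium hexacarbonyl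
Product: 11 pentacarbonyl{methoxy[(4S,5S)-5-Ar-4-methyl-4,5-dihydrofuran-2-yl]methylidene}chromium, via the 5-lithio-2,3-dihydrofuran 9 (not isolated), via the lithium acylchromate 10 (not isolated)
Conditions: t-BuLi, THF, −78 → 0 °C; Cr(CO)6, Et2O, 0 °C → rt; MeOTf, CH2Cl2, 0 °C
Reagents that add atoms: methyl trifluoromethanesulfonate, COS(=O)(=O)C(F)(F)F
Why: Fischer carbene synthesis: the vinylic C–H next to the ring oxygen is the kinetically most acidic site of a 2,3-dihydrofuran, the vinyllithium adds to a CO ligand of Cr(CO)6, and the hard methylating agent alkylates the acylchromate on oxygen, all without involving the sp3 stereocentres.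

Step 6
Reactants: 12 (E)-1-bromoprop-1-ene; 13 ethynyltriisopropylsilane
Product: 14 (E)-triisopropyl(pent-3-en-1-yn-1-yl)silane
Conditions: Pd(PPh3)2Cl2 (2 mol %), CuI (4 mol %), i-Pr2NH, THF, rt
Reagents that add atoms: none
Why: Sonogashira coupling of an alkenyl bromide proceeds with retention of alkene geometry, and the silyl group makes the enyne non-volatile so that it can be purified.

Step 7
Reactants: 14 (E)-triisopropyl(pent-3-en-1-yn-1-yl)silane
Product: 15 (E)-pent-3-en-1-yne
Conditions: Bu4NF·3H2O, DMSO, rt; product distilled from the pot into a −78 °C trap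
Reagents that add atoms: none
Why: Fluoride-mediated protodesilylation of a silylalkyne leaves the E-alkene untouched, and the high-boiling solvent lets the volatile enyne be distilled straight out for use in the next step.

Step 8
Reactants: 11 pentacarbonyl{methoxy[(4S,5S)-5-Ar-4-methyl-4,5-dihydrofuran-2-yl]methylidene}chromium; 15 (E)-pent-3-en-1-yne
Product: 17 (2S,3S)-2-Ar-7-methoxy-3-methyl-5-[(E)-prop-1-enyl]-2,3-dihydrobenzofuran-4-ol, via the η6-tricarbonylchromium phenol complex 16 (not isolated)
Conditions: 15 (3 equiv), THF (0.05 M), 55 °C, sealed tube, Ar; then air, hν, Et2O, rt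
Reagents that add atoms: none
Why: Dötz benzannulation: thermal loss of one CO from the zerovalent chromium carbene complex opens a site for the alkyne, which inserts into the Cr=C bond (forming C6–C7) to give a vinylcarbene, and CO insertion (forming C4–C5) then gives a chromium-bound dienylketene. Ring A closes by a thermal six-electron disrotatory electrocyclisation of this dienylketene (forming C3a–C4), and the cyclohexadienone tautomerises to the phenol, which stays η6-bound to Cr(CO)3 until air and light release it. The closest known reactions are benzannulations of cyclic 2-oxacycloalkenyl(methoxy)carbene complexes of chromium with terminal alkynes and of alkenylcarbene complexes with conjugated enynes. No stereocentre is formed: C2 and C3 are sp3 spectators outside the reacting π system under neutral conditions, and the E-alkene of the enyne is carried through unchanged. The regiochemistry needed (terminal CH next to the carbene carbon, propenyl-bearing carbon next to the inserted CO) is the normal steric outcome for a terminal alkyne. The alkyne should react in preference to the alkene because alkynes insert into the electrophilic carbene far faster, and benzannulation should win over cyclopentannulation because the carbene is an alkenyl(alkoxy)carbene of chromium in THF.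

Step 9
Reactants: 17 (2S,3S)-2-Ar-7-methoxy-3-methyl-5-[(E)-prop-1-enyl]-2,3-dihydrobenzofuran-4-ol
Product: 18 (2S,3S)-2-Ar-7-methoxy-3-methyl-5-[(E)-prop-1-enyl]-2,3-dihydrobenzofuran-4-yl trifluoromethanesulfonate
Conditions: Tf2O, pyridine, CH2Cl2, −20 → 0 °C
Reagents that add atoms: trifluoromethanesulfonic anhydride, O=S(=O)(OS(=O)(=O)C(F)(F)F)C(F)(F)F
Why: O-sulfonylation of the phenol under pyridine buffering, done at once because the electron-rich hydroquinone monoether is air-sensitive, turns the unwanted C4 oxygen into a leaving group for palladium.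

Step 10
Reactants: 18 (2S,3S)-2-Ar-7-methoxy-3-methyl-5-[(E)-prop-1-enyl]-2,3-dihydrobenzofuran-4-yl trifluoromethanesulfonate
Product: 19 (2S,3S)-2-Ar-7-methoxy-3-methyl-5-[(E)-prop-1-enyl]-2,3-dihydrobenzofuran
Conditions: Pd(OAc)2 (10 mol %), dppf (12 mol %), Et3N, HCO2H, DMF, 80 °C
Reagents that add atoms: none
Why: Palladium-catalysed formate reduction of an aryl triflate (oxidative addition of zerovalent palladium, triflate–formate exchange, loss of CO2, reductive elimination of Ar–H), a deoxygenation known to work on di-ortho-substituted phenol triflates with a chelating ferrocenyl diphosphine.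

Step 11
Reactants: 19 (2S,3S)-2-Ar-7-methoxy-3-methyl-5-[(E)-prop-1-enyl]-2,3-dihydrobenzofuran
Product: 20 5-[(2S,3S)-7-methoxy-3-methyl-5-[(E)-prop-1-enyl]-2,3-dihydrobenzofuran-2-yl]-2,3-dimethoxyphenol (CNP0299956.1)
Conditions: Bu4NF, AcOH, THF, 0 °C
Reagents that add atoms: none
Why: Fluoride cleavage of the aryl silyl ether, buffered with acetic acid so that the freed phenol is not left as an oxidisable phenoxide and the benzylic C2–O bond sees neither strong acid nor strong base.

Compound list
1 | 3-hydroxy-4,5-dimethoxybenzaldehyde | COc1cc(C=O)cc(O)c1OC | starting material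
2 | 3,4-dimethoxy-5-(triisopropylsilyloxy)benzaldehyde | COc1cc(C=O)cc(O[Si](C(C)C)(C(C)C)C(C)C)c1OC | intermediate
3 | (R)-but-3-yn-2-ol | C[C@@H](O)C#C | starting material
4 | (R)-but-3-yn-2-yl methanesulfonate | C[C@@H](OS(C)(=O)=O)C#C | intermediate
5 | (P)-buta-1,2-dienyl(ethyl)zinc | [H]C(C)=[C@]=C([H])[Zn]CC | intermediate
6 | (1S,2S)-1-[3,4-dimethoxy-5-(triisopropylsilyloxy)phenyl]-2-methylbut-3-yn-1-ol (anti) | C#C[C@H](C)[C@@H](c1cc(O[Si](C(C)C)(C(C)C)C(C)C)c(OC)c(OC)c1)O | intermediate
7 | (2S,3S)-2-[3,4-dimethoxy-5-(triisopropylsilyloxy)phenyl]-3-methyl-2,3-dihydrofuran (trans) | C1=C[C@H](C)[C@@H](c2cc(O[Si](C(C)C)(C(C)C)C(C)C)c(OC)c(OC)c2)O1 | intermediate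
8 | chromium hexacarbonyl, Cr(CO)6 | [Cr](=C=O)(=C=O)(=C=O)(=C=O)(=C=O)=C=O | starting material
9 | {(4S,5S)-5-[3,4-dimethoxy-5-(triisopropylsilyloxy)phenyl]-4-methyl-4,5-dihydrofuran-2-yl}lithium | [Li]C1=C[C@H](C)[C@@H](c2cc(O[Si](C(C)C)(C(C)C)C(C)C)c(OC)c(OC)c2)O1 | intermediate
10 | lithium pentacarbonyl({(4S,5S)-5-[3,4-dimethoxy-5-(triisopropylsilyloxy)phenyl]-4-methyl-4,5-dihydrofuran-2-yl}carbonyl)chromate | [Li+].[O-]C(=[Cr](=C=O)(=C=O)(=C=O)(=C=O)=C=O)C1=C[C@H](C)[C@@H](c2cc(O[Si](C(C)C)(C(C)C)C(C)C)c(OC)c(OC)c2)O1 | intermediate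
11 | pentacarbonyl(methoxy{(4S,5S)-5-[3,4-dimethoxy-5-(triisopropylsilyloxy)phenyl]-4-methyl-4,5-dihydrofuran-2-yl}methylidene)chromium | COC(=[Cr](=C=O)(=C=O)(=C=O)(=C=O)=C=O)C1=C[C@H](C)[C@@H](c2cc(O[Si](C(C)C)(C(C)C)C(C)C)c(OC)c(OC)c2)O1 | intermediate
12 | (E)-1-bromoprop-1-ene | C/C=C/Br | starting material
13 | ethynyltriisopropylsilane | C#C[Si](C(C)C)(C(C)C)C(C)C | starting material
14 | (E)-triisopropyl(pent-3-en-1-yn-1-yl)silane | C/C=C/C#C[Si](C(C)C)(C(C)C)C(C)C | intermediate
15 | (E)-pent-3-en-1-yne | C/C=C/C#C | intermediate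
16 | tricarbonylchromium complex of 17, Cr(CO)3 η6-bound to ring A | C/C=C/c1cc(OC)c2c(c1O)[C@H](C)[C@@H](c3cc(O[Si](C(C)C)(C(C)C)C(C)C)c(OC)c(OC)c3)O2.[Cr](=C=O)(=C=O)=C=O | intermediate
17 | (2S,3S)-2-[3,4-dimethoxy-5-(triisopropylsilyloxy)phenyl]-7-methoxy-3-methyl-5-[(E)-prop-1-enyl]-2,3-dihydrobenzofuran-4-ol | C/C=C/c1cc(OC)c2c(c1O)[C@H](C)[C@@H](c3cc(O[Si](C(C)C)(C(C)C)C(C)C)c(OC)c(OC)c3)O2 | intermediate
18 | (2S,3S)-2-[3,4-dimethoxy-5-(triisopropylsilyloxy)phenyl]-7-methoxy-3-methyl-5-[(E)-prop-1-enyl]-2,3-dihydrobenzofuran-4-yl trifluoromethanesulfonate | C/C=C/c1cc(OC)c2c(c1OS(=O)(=O)C(F)(F)F)[C@H](C)[C@@H](c3cc(O[Si](C(C)C)(C(C)C)C(C)C)c(OC)c(OC)c3)O2 | intermediate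
19 | (2S,3S)-2-[3,4-dimethoxy-5-(triisopropylsilyloxy)phenyl]-7-methoxy-3-methyl-5-[(E)-prop-1-enyl]-2,3-dihydrobenzofuran | C/C=C/c1cc(OC)c2c(c1)[C@H](C)[C@@H](c3cc(O[Si](C(C)C)(C(C)C)C(C)C)c(OC)c(OC)c3)O2 | intermediate
20 | 5-[(2S,3S)-7-methoxy-3-methyl-5-[(E)-prop-1-enyl]-2,3-dihydrobenzofuran-2-yl]-2,3-dimethoxyphenol | C/C=C/c1cc(OC)c2c(c1)[C@H](C)[C@@H](c1cc(O)c(OC)c(OC)c1)O2 | target

Total step count: 11.
Longest linear sequence: 8 steps (steps 2, 3, 4, 5, 8, 9, 10, 11 from (R)-but-3-yn-2-ol; the same length from aldehyde 1 through step 1).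

Steps most likely to fail

Step 5. The metalation may lose its site selectivity: t-BuLi could remove the benzylic C2–H (next to oxygen and ring B) or an aryl hydrogen ortho to a methoxy or silyloxy group instead of the vinylic hydrogen, leading to epimerisation at C2 or ring opening. The fallback sets out from alkynol 6. The molybdenum-mediated cyclisation (Mo(CO)6, Et3N, Et2O, hν) is run in the presence of Bu3SnOTf, so that the cyclic vinylmolybdenum intermediate is trapped by tin and not by a proton, giving tributyl{(4S,5S)-5-Ar-4-methyl-4,5-dihydrofuran-2-yl}stannane F1. Tin–lithium exchange (n-BuLi, THF, −78 °C) is fast and site-specific and gives the lithio compound 9, where the route is rejoined (Cr(CO)6, then MeOTf, to 11).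

Step 8. The conjugated enyne may be consumed by oligomerisation or double insertion, the vinylcarbene intermediate may be diverted by the neighbouring alkene before CO insertion, or the very electron-rich phenol may be over-oxidised towards a quinone during decomplexation. The fallback sets out from carbene complex 11 and keeps the benzannulation but no longer delivers the propenyl group in it. The commercially available, non-conjugated pent-1-en-4-yne (an alkyl-type terminal alkyne, the best-behaved class of partner) is used in THF at 55 °C. This gives the η6-tricarbonylchromium complex F2, which is decomplexed in air and light to (2S,3S)-5-allyl-2-Ar-7-methoxy-3-methyl-2,3-dihydrobenzofuran-4-ol F3. The allyl group is then moved into conjugation with RuHCl(CO)(PPh3)3 (toluene, 80 °C), a hydride addition–elimination isomerisation that favours the E-propenyl arene. The route is rejoined at phenol 17.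

Step 10. Oxidative addition into the di-ortho-substituted, electron-rich C4–OTf bond may be slow, so that S–O cleavage back to the phenol, or reduction or migration of the propenyl double bond by palladium hydride, takes over. The fallback sets out from complex 16, kept under argon and not aired. Triflation (Tf2O, i-Pr2NEt, CH2Cl2, −78 °C) gives the η6-tricarbonylchromium complex of the triflate F4, in which the electron-withdrawing Cr(CO)3 group strongly accelerates oxidative addition. Formate reduction (Pd(OAc)2, dppf, Et3N, HCO2H, DMF, rt) then gives the η6-tricarbonylchromium complex of the deoxygenated arene F5. Air and light release the arene, and the route is rejoined at 19.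

Further compounds
F1 | step 5 | tributyl{(4S,5S)-5-[3,4-dimethoxy-5-(triisopropylsilyloxy)phenyl]-4-methyl-4,5-dihydrofuran-2-yl}stannane | CCCC[Sn](CCCC)(CCCC)C1=C[C@H](C)[C@@H](c2cc(O[Si](C(C)C)(C(C)C)C(C)C)c(OC)c(OC)c2)O1
F2 | step 8 | tricarbonylchromium complex of F3, Cr(CO)3 η6-bound to ring A | C=CCc1cc(OC)c2c(c1O)[C@H](C)[C@@H](c3cc(O[Si](C(C)C)(C(C)C)C(C)C)c(OC)c(OC)c3)O2.[Cr](=C=O)(=C=O)=C=O
F3 | step 8 | (2S,3S)-5-allyl-2-[3,4-dimethoxy-5-(triisopropylsilyloxy)phenyl]-7-methoxy-3-methyl-2,3-dihydrobenzofuran-4-ol | C=CCc1cc(OC)c2c(c1O)[C@H](C)[C@@H](c3cc(O[Si](C(C)C)(C(C)C)C(C)C)c(OC)c(OC)c3)O2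
F4 | step 10 | tricarbonylchromium complex of triflate 18, Cr(CO)3 η6-bound to ring A | C/C=C/c1cc(OC)c2c(c1OS(=O)(=O)C(F)(F)F)[C@H](C)[C@@H](c3cc(O[Si](C(C)C)(C(C)C)C(C)C)c(OC)c(OC)c3)O2.[Cr](=C=O)(=C=O)=C=O
F5 | step 10 | tricarbonylchromium complex of 19, Cr(CO)3 η6-bound to ring A | C/C=C/c1cc(OC)c2c(c1)[C@H](C)[C@@H](c3cc(O[Si](C(C)C)(C(C)C)C(C)C)c(OC)c(OC)c3)O2.[Cr](=C=O)(=C=O)=C=O
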